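The route rests on disconnecting C8–C9, the bond shared by the five-membered ring B (C5, C6, C8, C9, C10) and the six-membered ring C (C8, C9, C11–C14), together with C13–C14. A thermal intramolecular Diels–Alder reaction of a ring-A triene, whose C10 carries a 1-chloro-2-siloxy diene (C9=C11–C12=C13) and whose C5 carries the alkene C8=C14 with a propargyl arm, closes rings B and C in one operation and creates the quaternary C8 and the C9 stereocentre. The chlorine left at C13 then drives a 5-exo-dig radical closure of ring D; reduction at C12 triggers lactonisation onto C20.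

Key step: step 16

Remark on numbering: gibberellane numbering is used throughout (ring A C1–C5 and C10; ring B C5, C6, C8, C9, C10; ring C C8, C9, C11–C14; ring D C8, C13–C16; C17 methylidene carbon, C18 methyl, C7, C19 and C20 carboxyl carbons); α means the face of ring A that carries C19 and C20, β the other face.
Assumption 1: the antipode of the chromium salen catalyst in step 3 is the one that gives the (S)-configured quaternary centre; should the sense of induction be the opposite, the enantiomeric catalyst is taken.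
Assumption 2: C6 is expected to form in step 9 as a mixture of epimers; it is written without configuration in 17–29 and is set by equilibration in step 19.

Step 1
Reactants: 1 2-methylidenepropane-1,3-diol
Product: 2 2-{[(tert-butyldiphenylsilyl)oxy]methyl}prop-2-en-1-ol
Conditions: TBDPSCl (1 equiv), imidazole, 1 (3 equiv), THF, 0 °C to rt
Reagents that add atoms: tert-butyl(chloro)diphenylsilane CC(C)(C)[Si](Cl)(c1ccccc1)c1ccccc1
Why: Silyl ether formation on a symmetrical diol used in excess should give mainly the mono-ether; no stereocentre is involved.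

Step 2
Reactants: 2 2-{[(tert-butyldiphenylsilyl)oxy]methyl}prop-2-en-1-ol
Product: 3 2-{[(tert-butyldiphenylsilyl)oxy]methyl}prop-2-enal
Conditions: MnO2, CH2Cl2, rt
Reagents that add atoms: none
Why: Allylic oxidation with MnO2 should stop at the enal and leave the silyl ether intact.

Step 3
Reactants: 3 2-{[(tert-butyldiphenylsilyl)oxy]methyl}prop-2-enal; 4 (1E)-3-[(tert-butyldimethylsilyl)oxy]-N,N-dimethylbuta-1,3-dien-1-amine
Product: 6 (1S)-1-{[(tert-butyldiphenylsilyl)oxy]methyl}-4-oxocyclohex-2-ene-1-carbaldehyde, via aminocyclohexene cycloadduct 5 (not isolated)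
Conditions: [(1S,2S)-N,N'-bis(3,5-di-tert-butylsalicylidene)cyclohexane-1,2-diaminato]chromium hexafluoroantimonate (5 mol %), 4 Å MS, CH2Cl2, −40 °C; then AcCl, Et2O, −78 °C
Reagents that add atoms: none
Why: Catalytic asymmetric Diels–Alder reaction of a 1-amino-3-siloxy diene with an α-substituted acrolein, in which the chiral Lewis acid binds the aldehyde and shields one face so that the quaternary C10 centre is set by the catalyst; acetyl chloride then removes the amine and the silyl group to unveil the enone.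

Step 4
Reactants: 6 (1S)-1-{[(tert-butyldiphenylsilyl)oxy]methyl}-4-oxocyclohex-2-ene-1-carbaldehyde
Product: 8 methyl (1S)-1-{[(tert-butyldiphenylsilyl)oxy]methyl}-4-oxocyclohex-2-ene-1-carboxylate, via carboxylic acid 7 (not isolated)
Conditions: NaClO2, NaH2PO4, 2-methylbut-2-ene, t-BuOH/H2O, 0 °C to rt; then TMSCHN2, PhMe/MeOH, 0 °C
Reagents that add atoms: sodium chlorite [Na+].[O-]Cl=O; (trimethylsilyl)diazomethane C[Si](C)(C)C=[N+]=[N-]
Why: Pinnick oxidation of the non-enolisable aldehyde followed by esterification with the diazoalkane should give the C20 methyl ester without touching the stereocentre or the enone.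

Step 5
Reactants: 8 methyl (1S)-1-{[(tert-butyldiphenylsilyl)oxy]methyl}-4-oxocyclohex-2-ene-1-carboxylate
Product: 9 methyl (1S)-1-{[(tert-butyldiphenylsilyl)oxy]methyl}-3-iodo-4-oxocyclohex-2-ene-1-carboxylate
Conditions: I2, pyridine, CH2Cl2, 0 °C to rt
Reagents that add atoms: iodine II
Why: α-Iodination of the enone by conjugate addition of pyridine, iodination of the enolate and elimination (addition–elimination) should place iodine at C4.

Step 6
Reactants: 9 methyl (1S)-1-{[(tert-butyldiphenylsilyl)oxy]methyl}-3-iodo-4-oxocyclohex-2-ene-1-carboxylate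
Product: 10 dimethyl (1S)-1-{[(tert-butyldiphenylsilyl)oxy]methyl}-4-oxocyclohex-2-ene-1,3-dicarboxylate
Conditions: Pd(OAc)2 (5 mol %), PPh3, CO (1 atm), MeOH, Et3N, DMF, 60 °C
Reagents that add atoms: carbon monoxide [C-]#[O+]; methanol CO
Why: Palladium-catalysed methoxycarbonylation of the vinyl iodide (oxidative addition, CO insertion, methanolysis) should install the C19 ester and give a doubly activated alkylidene β-keto ester.

Step 7
Reactants: 11 3-bromo-2-(bromomethyl)prop-1-ene; 12 lithium (trimethylsilyl)acetylide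
Product: 13 [4-(bromomethyl)pent-4-en-1-yn-1-yl]trimethylsilane
Conditions: CuBr·SMe2 (10 mol %), 11 (3 equiv), THF, −40 to 0 °C
Reagents that add atoms: none
Why: Copper-catalysed substitution of one allylic bromide by the acetylide, in which the symmetrical allyl unit makes the SN2 and SN2′ products identical and the excess of 11 suppresses double substitution.

Step 8
Reactants: 13 [4-(bromomethyl)pent-4-en-1-yn-1-yl]trimethylsilane
Product: 14 methyl 3-methylidene-6-(trimethylsilyl)hex-5-ynoate
Conditions: Pd(OAc)2 (3 mol %), PPh3, CO (5 bar), MeOH, i-Pr2NEt, THF, 40 °C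
Reagents that add atoms: carbon monoxide [C-]#[O+]; methanol CO
Why: Palladium-catalysed methoxycarbonylation of the allylic bromide through a π-allyl complex should give the β,γ-unsaturated ester, the symmetrical allyl unit removing any regiochemical issue.

Step 9
Reactants: 14 methyl 3-methylidene-6-(trimethylsilyl)hex-5-ynoate; 10 dimethyl (1S)-1-{[(tert-butyldiphenylsilyl)oxy]methyl}-4-oxocyclohex-2-ene-1,3-dicarboxylate
Product: 17 dimethyl (1S)-1-{[(tert-butyldiphenylsilyl)oxy]methyl}-2-[1-methoxy-3-methylidene-1-oxo-6-(trimethylsilyl)hex-5-yn-2-yl]-3-methyl-4-oxocyclohexane-1,3-dicarboxylate (ring esters and C5 side chain all α; C6 epimers), via lithium dienolate 15 (not isolated), via lithium keto ester enolate 16 (not isolated)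
Conditions: LiN(i-Pr)2, THF, −78 °C; add 10, −78 °C; then MeI, HMPA, −78 to 0 °C
Reagents that add atoms: iodomethane CI
Why: Michael addition followed by enolate alkylation, in which dienolate 15 attacks through its α-carbon C6 at C5 anti to the bulky pseudo-axial silyloxymethyl group (C6 cis to the C10 ester) and methyl iodide then alkylates enolate 16 at C4 anti to the new C5 substituent and to the axial C10 ester (CH3 β).

Step 10
Reactants: 17 the keto triester of step 9
Product: 18 dimethyl 1-{[(tert-butyldiphenylsilyl)oxy]methyl}-4-hydroxy-2-[1-methoxy-3-methylidene-1-oxo-6-(trimethylsilyl)hex-5-yn-2-yl]-3-methylcyclohexane-1,3-dicarboxylate (C3 alcohol epimers)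
Conditions: NaBH4, MeOH, 0 °C to rt
Reagents that add atoms: none
Why: Hydride reduction of the ketone in the presence of esters; the configuration at C3 is irrelevant because the centre is removed in step 11.

Step 11
Reactants: 18 the C3 alcohol of step 10
Product: 19 dimethyl 1-{[(tert-butyldiphenylsilyl)oxy]methyl}-2-[1-methoxy-3-methylidene-1-oxo-6-(trimethylsilyl)hex-5-yn-2-yl]-3-methylcyclohex-4-ene-1,3-dicarboxylate
Conditions: methyl N-(triethylammoniosulfonyl)carbamate (Burgess reagent), PhMe, 80 °C
Reagents that add atoms: none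
Why: Burgess dehydration by syn-elimination of the sulfamate, in which the quaternary C4 leaves only the C2 hydrogens, so that the C2=C3 alkene is the only possible product.

Step 12
Reactants: 19 the cyclohexene triester of step 11
Product: 20 dimethyl 1-(hydroxymethyl)-2-(1-methoxy-3-methylidene-1-oxohex-5-yn-2-yl)-3-methylcyclohex-4-ene-1,3-dicarboxylate
Conditions: TBAF, AcOH, THF, 0 °C to rt
Reagents that add atoms: none
Why: Fluoride cleaves the O–Si and the alkynyl C–Si bonds, and acetic acid buffers the alkoxide so that neither lactonisation onto C7 nor migration of the C8=C14 double bond should set in.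

Step 13
Reactants: 20 the primary alcohol of step 12
Product: 21 dimethyl 1-formyl-2-(1-methoxy-3-methylidene-1-oxohex-5-yn-2-yl)-3-methylcyclohex-4-ene-1,3-dicarboxylate
Conditions: Dess–Martin periodinane, NaHCO3, CH2Cl2, 0 °C to rt
Reagents that add atoms: none
Why: Dess–Martin oxidation of the neopentyl primary alcohol should give the non-enolisable C9 aldehyde.

Step 14
Reactants: 21 the aldehyde of step 13; 22 1-chloro-3-(triphenyl-λ5-phosphanylidene)propan-2-one
Product: 23 dimethyl 1-[(1E)-4-chloro-3-oxobut-1-en-1-yl]-2-(1-methoxy-3-methylidene-1-oxohex-5-yn-2-yl)-3-methylcyclohex-4-ene-1,3-dicarboxylate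
Conditions: PhMe, 90 °C
Reagents that add atoms: none
Why: Wittig reaction of the stabilised ylide with the hindered aldehyde should give the (E)-enone that carries C11, C12 and the chlorinated C13.

Step 15
Reactants: 23 the chloromethyl enone of step 14
Product: 24 dimethyl 1-[(1E,3Z)-3-[(tert-butyldimethylsilyl)oxy]-4-chlorobuta-1,3-dien-1-yl]-2-(1-methoxy-3-methylidene-1-oxohex-5-yn-2-yl)-3-methylcyclohex-4-ene-1,3-dicarboxylate
Conditions: TBSOTf, Et3N, CH2Cl2, −78 to 0 °C
Reagents that add atoms: tert-butyldimethylsilyl trifluoromethanesulfonate CC(C)(C)[Si](C)(C)OS(=O)(=O)C(F)(F)F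
Why: Soft enolisation and O-silylation on the only enolisable side of the ketone should give the (Z)-configured 1-chloro-2-siloxy diene (silyl enol ether formation).

Step 16
Reactants: 24 the siloxy chlorodiene of step 15
Product: 26 trimethyl 13-chloro-12-oxo-13,16-secogibberell-2-en-16-yne-7,19,20-trioate (A/B trans; B/C cis; C13 and C6 epimers), via cycloadduct silyl enol ether 25 (not isolated)
Conditions: BHT, 2,6-di-tert-butylpyridine (0.2 equiv), 1,2-dichlorobenzene, 175 °C, sealed tube; then 1 M HCl, THF, 0 °C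
Reagents that add atoms: none
Why: Heating brings the s-cis 1-chloro-2-siloxy diene (C9=C11–C12=C13) over the tethered alkene C8=C14, and a concerted, asynchronous [4+2] cycloaddition forms C8–C9 and C13–C14 to give silyl enol ether 25, which aqueous acid hydrolyses to ketone 26. The closest known reaction type is the thermal type 1 intramolecular Diels–Alder reaction of 1,3,8-nonatrienes that carry a 2-siloxy diene and an unactivated alkene. Ring B (five-membered) closes through the new C8–C9 bond across the three-atom tether C10–C5–C6 in the fused mode, and ring C (six-membered) is the cyclohexene of the cycloaddition itself, completed by C13–C14. C8 is controlled by the transition-state topology, because the propargyl arm on the internal dienophile carbon stays exo, away from the siloxy diene, so that the tether is endo and rings B and C become cis-fused (C11 and C14 cis); C9 is controlled by the C10 and C5 centres of ring A, the diene adding on the α face where C11 is pseudo-equatorial on the emerging trans-fused A/B hydrindane and cis to the C10 ester. The step needs site selectivity for the alkene over the alkyne, secured by ring size (the alkyne could react only through a seven-membered tether ring), and regioselectivity, secured by the tether and matched by the polarity of the diene terminus C13 and the unsubstituted alkene carbon C14. C13 and C6 need no control here, since C13 becomes a radical centre in step 18 and C6 is equilibrated in step 19.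

Step 17
Reactants: 26 the tricyclic chloro ketone of step 16
Product: 27 trimethyl 13-chloro-2β,3β-dihydroxy-12-oxo-13,16-secogibberell-16-yne-7,19,20-trioate
Conditions: OsO4 (2 mol %), 4-methylmorpholine N-oxide, acetone/H2O, 0 °C to rt
Reagents that add atoms: osmium tetroxide O=[Os](=O)(=O)=O; 4-methylmorpholine N-oxide C[N+]1([O-])CCOCC1; water O
Why: Catalytic syn-dihydroxylation of the only alkene, in which the reagent adds from the β face because the axial C19 and C20 ester groups cover the α face, which sets C2 and C3; the alkyne is much less reactive.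

Step 18
Reactants: 27 the chloro ketone diol of step 17
Product: 28 trimethyl 2β,3β-dihydroxy-12-oxogibberell-16-ene-7,19,20-trioate (C6 epimers)
Conditions: Bu3SnH (slow addition), AIBN (cat.), PhH, 80 °C
Reagents that add atoms: none
Why: Tin hydride radical cyclisation, in which chlorine abstraction gives the C13 α-keto radical from either C13 epimer, 5-exo-dig attack on the alkyne of the axial propargyl arm closes ring D, the vinyl radical takes hydrogen to leave the exocyclic methylidene, and the bridge fixes the configuration of C13.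

Step 19
Reactants: 28 the tetracyclic keto triester of step 18
Product: 30 7,19-dimethyl ester of 2β,3β,12α-trihydroxygibberell-16-ene-7,19,20-trioic acid 20,12-lactone, via lithium 12α-alkoxide 29 (not isolated)
Conditions: LiBH(s-Bu)3, THF, −78 to 0 °C; then NaOMe, MeOH, rt; AcOH
Reagents that add atoms: none
Why: Ketone reduction, lactonisation and epimerisation, in which the bulky hydride attacks C12 from the side away from the axial C10 substituent to give the axial 12α-alkoxide 29, which alone can lactonise onto the C20 ester, and methoxide then equilibrates C6 to the 6β-ester, expected to be more stable because it is trans to the quaternary C4.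

Step 20
Reactants: 30 the lactone dimethyl ester of step 19
Product: 31 2β,3β,12α-trihydroxygibberell-16-ene-7,19,20-trioic acid 20,12-lactone (CNP0212122.1)
Conditions: n-PrSLi, HMPA, rt; then 1 M HCl
Reagents that add atoms: none
Why: SN2 demethylation of the two hindered methyl esters by thiolate at the methyl carbons avoids attack at the neopentyl carbonyl groups, and acidification re-closes the bridged lactone should it have opened.

Compound list
1 | 2-methylidenepropane-1,3-diol | C=C(CO)CO | starting material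
2 | 2-{[(tert-butyldiphenylsilyl)oxy]methyl}prop-2-en-1-ol | C=C(CO)CO[Si](c1ccccc1)(c1ccccc1)C(C)(C)C | intermediate
3 | 2-{[(tert-butyldiphenylsilyl)oxy]methyl}prop-2-enal | C=C(C=O)CO[Si](c1ccccc1)(c1ccccc1)C(C)(C)C | intermediate
4 | (1E)-3-[(tert-butyldimethylsilyl)oxy]-N,N-dimethylbuta-1,3-dien-1-amine | CN(C)/C=C/C(=C)O[Si](C)(C)C(C)(C)C | starting material
5 | (1S)-4-[(tert-butyldimethylsilyl)oxy]-1-{[(tert-butyldiphenylsilyl)oxy]methyl}-2-(dimethylamino)cyclohex-3-ene-1-carbaldehyde (C2 unassigned) | O=C[C@@]1(CO[Si](c2ccccc2)(c2ccccc2)C(C)(C)C)CCC(O[Si](C)(C)C(C)(C)C)=CC1N(C)C | intermediate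
6 | (1S)-1-{[(tert-butyldiphenylsilyl)oxy]methyl}-4-oxocyclohex-2-ene-1-carbaldehyde | O=C[C@@]1(CO[Si](c2ccccc2)(c2ccccc2)C(C)(C)C)CCC(=O)C=C1 | intermediate
7 | (1S)-1-{[(tert-butyldiphenylsilyl)oxy]methyl}-4-oxocyclohex-2-ene-1-carboxylic acid | OC(=O)[C@@]1(CO[Si](c2ccccc2)(c2ccccc2)C(C)(C)C)CCC(=O)C=C1 | intermediate
8 | methyl (1S)-1-{[(tert-butyldiphenylsilyl)oxy]methyl}-4-oxocyclohex-2-ene-1-carboxylate | COC(=O)[C@@]1(CO[Si](c2ccccc2)(c2ccccc2)C(C)(C)C)CCC(=O)C=C1 | intermediate
9 | methyl (1S)-1-{[(tert-butyldiphenylsilyl)oxy]methyl}-3-iodo-4-oxocyclohex-2-ene-1-carboxylate | COC(=O)[C@@]1(CO[Si](c2ccccc2)(c2ccccc2)C(C)(C)C)CCC(=O)C(I)=C1 | intermediate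
10 | dimethyl (1S)-1-{[(tert-butyldiphenylsilyl)oxy]methyl}-4-oxocyclohex-2-ene-1,3-dicarboxylate | COC(=O)[C@@]1(CO[Si](c2ccccc2)(c2ccccc2)C(C)(C)C)CCC(=O)C(C(=O)OC)=C1 | intermediate
11 | 3-bromo-2-(bromomethyl)prop-1-ene | C=C(CBr)CBr | starting material
12 | lithium (trimethylsilyl)acetylide | [Li+].[C-]#C[Si](C)(C)C | starting material
13 | [4-(bromomethyl)pent-4-en-1-yn-1-yl]trimethylsilane | C=C(CBr)CC#C[Si](C)(C)C | intermediate
14 | methyl 3-methylidene-6-(trimethylsilyl)hex-5-ynoate | COC(=O)CC(=C)CC#C[Si](C)(C)C | intermediate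
15 | lithium dienolate of 14 (lithium 1-methoxy-3-methylidene-6-(trimethylsilyl)hex-1-en-5-yn-1-olate) | [Li+].COC([O-])=CC(=C)CC#C[Si](C)(C)C | intermediate
16 | lithium enolate of the Michael adduct (C3–C4 enolate of the β-keto ester; C5 side chain cis to the C10 ester; C6 epimers) | [Li+].COC(=O)[C@@]1(CO[Si](c2ccccc2)(c2ccccc2)C(C)(C)C)CCC([O-])=C(C(=O)OC)[C@H]1C(C(=O)OC)C(=C)CC#C[Si](C)(C)C | intermediate
17 | dimethyl (1S)-1-{[(tert-butyldiphenylsilyl)oxy]methyl}-2-[1-methoxy-3-methylidene-1-oxo-6-(trimethylsilyl)hex-5-yn-2-yl]-3-methyl-4-oxocyclohexane-1,3-dicarboxylate (ring esters and side chain all α; silyloxymethyl and methyl β; C6 epimers) | COC(=O)[C@@]1(CO[Si](c2ccccc2)(c2ccccc2)C(C)(C)C)CCC(=O)[C@@](C)(C(=O)OC)[C@H]1C(C(=O)OC)C(=C)CC#C[Si](C)(C)C | intermediate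
18 | 4-hydroxy analogue of 17 (C3 alcohol epimers; other centres as in 17) | COC(=O)[C@@]1(CO[Si](c2ccccc2)(c2ccccc2)C(C)(C)C)CCC(O)[C@@](C)(C(=O)OC)[C@H]1C(C(=O)OC)C(=C)CC#C[Si](C)(C)C | intermediate
19 | dimethyl 1-{[(tert-butyldiphenylsilyl)oxy]methyl}-2-[1-methoxy-3-methylidene-1-oxo-6-(trimethylsilyl)hex-5-yn-2-yl]-3-methylcyclohex-4-ene-1,3-dicarboxylate (ring centres as in 17) | COC(=O)[C@@]1(CO[Si](c2ccccc2)(c2ccccc2)C(C)(C)C)CC=C[C@@](C)(C(=O)OC)[C@H]1C(C(=O)OC)C(=C)CC#C[Si](C)(C)C | intermediate
20 | dimethyl 1-(hydroxymethyl)-2-(1-methoxy-3-methylidene-1-oxohex-5-yn-2-yl)-3-methylcyclohex-4-ene-1,3-dicarboxylate (ring centres as in 17) | COC(=O)[C@@]1(CO)CC=C[C@@](C)(C(=O)OC)[C@H]1C(C(=O)OC)C(=C)CC#C | intermediate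
21 | dimethyl 1-formyl-2-(1-methoxy-3-methylidene-1-oxohex-5-yn-2-yl)-3-methylcyclohex-4-ene-1,3-dicarboxylate (ring centres as in 17) | COC(=O)[C@@]1(C=O)CC=C[C@@](C)(C(=O)OC)[C@H]1C(C(=O)OC)C(=C)CC#C | intermediate
22 | 1-chloro-3-(triphenyl-λ5-phosphanylidene)propan-2-one | ClCC(=O)C=P(c1ccccc1)(c1ccccc1)c1ccccc1 | starting material
23 | dimethyl 1-[(1E)-4-chloro-3-oxobut-1-en-1-yl]-2-(1-methoxy-3-methylidene-1-oxohex-5-yn-2-yl)-3-methylcyclohex-4-ene-1,3-dicarboxylate (ring centres as in 17) | COC(=O)[C@@]1(/C=C/C(=O)CCl)CC=C[C@@](C)(C(=O)OC)[C@H]1C(C(=O)OC)C(=C)CC#C | intermediate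
24 | dimethyl 1-[(1E,3Z)-3-[(tert-butyldimethylsilyl)oxy]-4-chlorobuta-1,3-dien-1-yl]-2-(1-methoxy-3-methylidene-1-oxohex-5-yn-2-yl)-3-methylcyclohex-4-ene-1,3-dicarboxylate (ring centres as in 17) | COC(=O)[C@@]1(/C=C/C(O[Si](C)(C)C(C)(C)C)=C/Cl)CC=C[C@@](C)(C(=O)OC)[C@H]1C(C(=O)OC)C(=C)CC#C | intermediate
25 | trimethyl 12-[(tert-butyldimethylsilyl)oxy]-13-chloro-13,16-secogibberella-2,11-dien-16-yne-7,19,20-trioate (A/B trans; B/C cis; C13 and C6 epimers) | C#CC[C@]12CC(Cl)C(O[Si](C)(C)C(C)(C)C)=C[C@H]1[C@@]1(CC=C[C@@](C)(C(=O)OC)[C@H]1C2C(=O)OC)C(=O)OC | intermediate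
26 | trimethyl 13-chloro-12-oxo-13,16-secogibberell-2-en-16-yne-7,19,20-trioate (C13 and C6 epimers) | C#CC[C@]12CC(Cl)C(=O)C[C@H]1[C@@]1(CC=C[C@@](C)(C(=O)OC)[C@H]1C2C(=O)OC)C(=O)OC | intermediate
27 | trimethyl 13-chloro-2β,3β-dihydroxy-12-oxo-13,16-secogibberell-16-yne-7,19,20-trioate (C13 and C6 epimers) | C#CC[C@]12CC(Cl)C(=O)C[C@H]1[C@@]1(C[C@H](O)[C@H](O)[C@@](C)(C(=O)OC)[C@H]1C2C(=O)OC)C(=O)OC | intermediate
28 | trimethyl 2β,3β-dihydroxy-12-oxogibberell-16-ene-7,19,20-trioate (C6 epimers) | C=C1C[C@]23C[C@H]1C(=O)C[C@H]2[C@@]2(C[C@H](O)[C@H](O)[C@@](C)(C(=O)OC)[C@H]2C3C(=O)OC)C(=O)OC | intermediate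
29 | trimethyl 2β,3β,12α-trihydroxygibberell-16-ene-7,19,20-trioate, formed as its lithium 12-alkoxide (C6 epimers) | C=C1C[C@]23C[C@H]1[C@@H](O)C[C@H]2[C@@]2(C[C@H](O)[C@H](O)[C@@](C)(C(=O)OC)[C@H]2C3C(=O)OC)C(=O)OC | intermediate
30 | 7,19-dimethyl ester of 2β,3β,12α-trihydroxygibberell-16-ene-7,19,20-trioic acid 20,12-lactone | C=C1C[C@]23C[C@H]1[C@@H]1C[C@H]2[C@@]2(C[C@H](O)[C@H](O)[C@@](C)(C(=O)OC)[C@H]2[C@@H]3C(=O)OC)C(=O)O1 | intermediate
31 | 2β,3β,12α-trihydroxygibberell-16-ene-7,19,20-trioic acid 20,12-lactone (CNP0212122.1) | C=C1C[C@]23C[C@H]1[C@@H]1C[C@H]2[C@@]2(C[C@H](O)[C@H](O)[C@@](C)(C(=O)O)[C@H]2[C@@H]3C(=O)O)C(=O)O1 | target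

Total step count: 20 steps.
Longest linear sequence: 18 steps (steps 1–6 and 9–20); steps 7 and 8 form the side branch that delivers 14.

Steps most likely to fail

Step 16. At the temperature that the unactivated 1,1-disubstituted alkene demands, the allylic chloride of the cycloadduct may ionise, migrate to C11 or be eliminated, and the cycloaddition itself may stay incomplete or take place on the wrong face of the diene. The fallback sets out from aldehyde 21 and removes the halogen so that more forcing conditions can be used. A Wittig reaction with commercial 1-(triphenyl-λ5-phosphanylidene)propan-2-one should give the methyl enone F1, and TBSOTf/Et3N the robust 2-siloxy diene F2. Heating at 200–210 °C should give the cycloadduct silyl enol ether F3, which 1 M HCl hydrolyses to the tricyclic ketone F4; OsO4 with 4-methylmorpholine N-oxide then gives the diol ketone F5. Ring D is closed without a radical, by amine–copper co-catalysed carbocyclisation (pyrrolidine, Cu(OTf)2, PPh3) of the less hindered C12–C13 enamine onto the alkyne, and the route is rejoined at 28.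

Step 9. The ambident dienolate may attack through its terminal carbon C14 (vinylogous Michael addition), or the addition may take place on the wrong face of C5. The fallback sets out from 10 and forms the C5–C6 bond by a sigmatropic shift with chirality transfer. Corey–Bakshi–Shibata reduction of the ketone gives the 3α-allylic alcohol F6, and saponification of 14 (LiOH) gives 3-methylidene-6-(trimethylsilyl)hex-5-ynoic acid F7. Coupling with DCC/DMAP gives the allylic ester F8. Ireland–Claisen rearrangement (KN(SiMe3)2, TMSCl, then warming; acidic work-up) delivers C6 to C5 suprafacially on the α face and gives the rearranged acid F9 with a C3=C4 double bond. Deconjugative α-methylation of its dianion (LiN(i-Pr)2, 2.2 equiv, then MeI) anti to the C5 substituent gives the C4-methylated acid F10, and esterification with (trimethylsilyl)diazomethane rejoins the route at 19.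

Step 18. The α-keto radical may be reduced by the tin hydride before it cyclises, or the stannyl radical may add to the terminal alkyne. The fallback sets out from 27 and replaces the radical by a polar closure. Zn/TMSCl converts the chloro ketone regiospecifically into the C12–C13 trimethylsilyl enol ether F11 (the diol is silylated as well). Ph3PAuCl/AgBF4 in CH2Cl2/MeOH should then effect the 5-exo-dig Conia-ene-type cyclisation with loss of the silyl groups, which comes back to 28.

Further compounds
F1 | step 16 | dimethyl 1-[(1E)-3-oxobut-1-en-1-yl]-2-(1-methoxy-3-methylidene-1-oxohex-5-yn-2-yl)-3-methylcyclohex-4-ene-1,3-dicarboxylate | COC(=O)[C@@]1(/C=C/C(C)=O)CC=C[C@@](C)(C(=O)OC)[C@H]1C(C(=O)OC)C(=C)CC#C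
F2 | step 16 | dimethyl 1-[(1E)-3-[(tert-butyldimethylsilyl)oxy]buta-1,3-dien-1-yl]-2-(1-methoxy-3-methylidene-1-oxohex-5-yn-2-yl)-3-methylcyclohex-4-ene-1,3-dicarboxylate | COC(=O)[C@@]1(/C=C/C(=C)O[Si](C)(C)C(C)(C)C)CC=C[C@@](C)(C(=O)OC)[C@H]1C(C(=O)OC)C(=C)CC#C
F3 | step 16 | trimethyl 12-[(tert-butyldimethylsilyl)oxy]-13,16-secogibberella-2,11-dien-16-yne-7,19,20-trioate | C#CC[C@]12CCC(O[Si](C)(C)C(C)(C)C)=C[C@H]1[C@@]1(CC=C[C@@](C)(C(=O)OC)[C@H]1C2C(=O)OC)C(=O)OC
F4 | step 16 | trimethyl 12-oxo-13,16-secogibberell-2-en-16-yne-7,19,20-trioate | C#CC[C@]12CCC(=O)C[C@H]1[C@@]1(CC=C[C@@](C)(C(=O)OC)[C@H]1C2C(=O)OC)C(=O)OC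
F5 | step 16 | trimethyl 2β,3β-dihydroxy-12-oxo-13,16-secogibberell-16-yne-7,19,20-trioate | C#CC[C@]12CCC(=O)C[C@H]1[C@@]1(C[C@H](O)[C@H](O)[C@@](C)(C(=O)OC)[C@H]1C2C(=O)OC)C(=O)OC
F6 | step 9 | dimethyl 1-{[(tert-butyldiphenylsilyl)oxy]methyl}-4α-hydroxycyclohex-2-ene-1,3-dicarboxylate | COC(=O)[C@@]1(CO[Si](c2ccccc2)(c2ccccc2)C(C)(C)C)CC[C@@H](O)C(C(=O)OC)=C1
F7 | step 9 | 3-methylidene-6-(trimethylsilyl)hex-5-ynoic acid | OC(=O)CC(=C)CC#C[Si](C)(C)C
F8 | step 9 | allylic ester of F6 with F7 | COC(=O)[C@@]1(CO[Si](c2ccccc2)(c2ccccc2)C(C)(C)C)CC[C@@H](OC(=O)CC(=C)CC#C[Si](C)(C)C)C(C(=O)OC)=C1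
F9 | step 9 | 2-[2,6-bis(methoxycarbonyl)-6-{[(tert-butyldiphenylsilyl)oxy]methyl}cyclohex-2-en-1-yl]-3-methylidene-6-(trimethylsilyl)hex-5-ynoic acid | COC(=O)[C@@]1(CO[Si](c2ccccc2)(c2ccccc2)C(C)(C)C)CCC=C(C(=O)OC)[C@H]1C(C(=O)O)C(=C)CC#C[Si](C)(C)C
F10 | step 9 | C4-methylated acid (free C7 acid corresponding to 19) | COC(=O)[C@@]1(CO[Si](c2ccccc2)(c2ccccc2)C(C)(C)C)CC=C[C@@](C)(C(=O)OC)[C@H]1C(C(=O)O)C(=C)CC#C[Si](C)(C)C
F11 | step 18 | trimethyl 2β,3β,12-tris[(trimethylsilyl)oxy]-13,16-secogibberell-12-en-16-yne-7,19,20-trioate | C#CC[C@]12CC=C(O[Si](C)(C)C)C[C@H]1[C@@]1(C[C@H](O[Si](C)(C)C)[C@H](O[Si](C)(C)C)[C@@](C)(C(=O)OC)[C@H]1C2C(=O)OC)C(=O)OC
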